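**Retrosynthetic overview**
1. The route rests on ring C, the 2-aryl dihydropyran O1–C2–C3–C4–C4a–C8a fused to ring A. It is cut at O1–C2 and C3–C4 into an o-quinone methide cation of ring A (O1, C8a, C4a, C4) and a ring B styrene (C2, C3), joined by an inverse-demand hetero-Diels–Alder reaction under a chiral phosphoric acid. The C4 methoxy group left by the cycloaddition is then hydrolysed and oxidised to the ketone, and the silyl ethers are removed.
2. Ring A partner: 6-silyloxy-2-hydroxy-3-lavandulyl-4-methoxybenzaldehyde, from 2,4,6-trihydroxybenzaldehyde by O4-methylation, monosilylation, ortho-iodination and Negishi coupling with (S)-lavandulylzinc iodide.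
3. Lavandulyl unit: Evans deconjugative alkylation of an N-senecioyl oxazolidinone with prenyl bromide sets the side-chain stereocenter; reduction and iodination give (S)-lavandulyl iodide.
4. Ring B partner: 2,4-bis(silyloxy)-5-methoxystyrene from 4-methoxyresorcinol by Vilsmeier formylation, silylation and Wittig methylenation.
5. Ring order: rings A and B are bought as arenes; ring C is the only ring formed, in the key step.

Key step: step 12

Assumption: the sense of induction of the chiral phosphoric acid in step 12 cannot be predicted with certainty; the enantiomer that favours the (2S) series is fixed in a first screen, and the route is written for it.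

Remark on descriptors: "lavandulyl" means 5-methyl-2-(prop-1-en-2-yl)hex-4-en-1-yl. The same spatial arrangement is (S) in lavandulol, its iodide and its zinc reagent, and (R) once the CH2 group is bound to the arene, because only the CIP priorities change.

**Step 1**
Reactants: 1 2,4,6-trihydroxybenzaldehyde
Product: 2 2,6-dihydroxy-4-methoxybenzaldehyde
Conditions: Me2SO4 (1.0 equiv), K2CO3 (1.0 equiv), acetone, 0 °C → rt
Reagents that add atoms: dimethyl sulfate, COS(=O)(=O)OC
Why: The 4-hydroxyl, para to the formyl group and the only phenol not hydrogen-bonded to it, is the most acidic, so one equivalent of base and dimethyl sulfate should give selective Williamson O-methylation at O4.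

**Step 2**
Reactants: 2 2,6-dihydroxy-4-methoxybenzaldehyde
Product: 3 2-(tert-butyldimethylsilyloxy)-6-hydroxy-4-methoxybenzaldehyde
Conditions: TBSCl (1.05 equiv), imidazole, CH2Cl2, 0 °C
Reagents that add atoms: tert-butyldimethylsilyl chloride, CC(C)(C)[Si](C)(C)Cl
Why: Once one of the two equivalent ortho phenols is silylated, the other is locked in a hydrogen bond to the aldehyde and is much less nucleophilic, so the silyl ether formation should stop at the mono-ether.

**Step 3**
Reactants: 3 2-(tert-butyldimethylsilyloxy)-6-hydroxy-4-methoxybenzaldehyde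
Product: 4 6-(tert-butyldimethylsilyloxy)-2-hydroxy-3-iodo-4-methoxybenzaldehyde
Conditions: NIS (1.05 equiv), DMF, 0 °C → rt, dark
Reagents that add atoms: N-iodosuccinimide, O=C1CCC(=O)N1I
Why: Electrophilic aromatic iodination should go to C3, ortho to the free chelated phenol and flanked only by OH and OMe, and not to C5, which is shielded by the bulky silyl ether; this is the usual ortho-to-hydroxyl selectivity of 2-hydroxy-4,6-dialkoxyaryl carbonyl compounds.

**Step 4**
Reactants: 5 (S)-4-benzyl-2-oxazolidinone; 6 3-methylbut-2-enoyl chloride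
Product: 8 (S)-4-benzyl-3-(3-methylbut-2-enoyl)oxazolidin-2-one, via lithium oxazolidinide 7 (not isolated)
Conditions: n-BuLi, THF, −78 °C; then 6, −78 → 0 °C
Reagents that add atoms: none
Why: N-acylation of the lithiated Evans oxazolidinone by an acid chloride is standard and installs the auxiliary that will control the lavandulyl stereocenter.

**Step 5**
Reactants: 8 (S)-4-benzyl-3-(3-methylbut-2-enoyl)oxazolidin-2-one; 9 prenyl bromide
Product: 11 (S)-4-benzyl-3-[(S)-5-methyl-2-(prop-1-en-2-yl)hex-4-enoyl]oxazolidin-2-one, via sodium dienolate 10 (not isolated)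
Conditions: NaHMDS (1.1 equiv), THF, −78 °C; then 9, −78 °C
Reagents that add atoms: none
Why: Evans deconjugative alkylation: γ-deprotonation of the s-cis enoyl imide gives the chelated (Z)-dienolate, which is alkylated at the α-carbon on the face opposite the benzyl group, so the (S) center is set by the auxiliary and the alkene moves into the isopropenyl position.

**Step 6**
Reactants: 11 (S)-4-benzyl-3-[(S)-5-methyl-2-(prop-1-en-2-yl)hex-4-enoyl]oxazolidin-2-one
Product: 12 (S)-lavandulol
Conditions: LiBH4, H2O (1 equiv), Et2O, 0 °C
Reagents that add atoms: none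
Why: Reductive cleavage of the N-acyl oxazolidinone with LiBH4 gives the primary alcohol without touching the alkenes or the α-stereocenter and returns the auxiliary.

**Step 7**
Reactants: 12 (S)-lavandulol
Product: 13 (S)-lavandulyl iodide
Conditions: PPh3, I2, imidazole, CH2Cl2, 0 °C → rt
Reagents that add atoms: iodine, II
Why: Appel-type iodination replaces the primary hydroxyl by SN2 at CH2, so the adjacent stereocenter is not involved.

**Step 8**
Reactants: 4 6-(tert-butyldimethylsilyloxy)-2-hydroxy-3-iodo-4-methoxybenzaldehyde; 13 (S)-lavandulyl iodide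
Product: 15 6-(tert-butyldimethylsilyloxy)-2-hydroxy-3-[(R)-lavandulyl]-4-methoxybenzaldehyde, via (S)-lavandulylzinc iodide 14 (not isolated)
Conditions: 13, Zn dust, LiCl, THF, 40 °C; then slow addition (2 equiv) to 4, Pd(OAc)2 (3 mol %), SPhos [2-dicyclohexylphosphino-2',6'-dimethoxybiphenyl] (6 mol %), THF, 25 °C
Reagents that add atoms: none
Why: Negishi coupling: zinc insertion into the primary iodide gives a homoallylic zinc reagent whose stereocenter is β to the metal and therefore secure, and Pd(OAc)2/SPhos couples primary alkylzinc halides with ortho-substituted aryl iodides in the presence of aldehydes and free phenols, the excess of zinc reagent covering any loss to the acidic OH.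

**Step 9**
Reactants: 16 4-methoxyresorcinol
Product: 18 2,4-dihydroxy-5-methoxybenzaldehyde, via aryl iminium chloride 17 (not isolated)
Conditions: POCl3, DMF, MeCN, 0 °C → rt; then H2O, 50 °C
Reagents that add atoms: N,N-dimethylformamide, CN(C)C=O; water, O
Why: Vilsmeier–Haack formylation should go to C6 of the resorcinol, para to one hydroxyl and ortho to the other and the only unhindered doubly activated position, and hydrolysis of the iminium salt releases the aldehyde.

**Step 10**
Reactants: 18 2,4-dihydroxy-5-methoxybenzaldehyde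
Product: 19 2,4-bis(tert-butyldimethylsilyloxy)-5-methoxybenzaldehyde
Conditions: TBSCl (2.4 equiv), imidazole (5 equiv), DMF, rt
Reagents that add atoms: tert-butyldimethylsilyl chloride, CC(C)(C)[Si](C)(C)Cl
Why: Exhaustive silyl ether formation with excess reagent in DMF also covers the chelated ortho phenol and gives protection that tolerates ylides and weak acid and keeps ring B from being too strong a donor at C2 later.

**Step 11**
Reactants: 19 2,4-bis(tert-butyldimethylsilyloxy)-5-methoxybenzaldehyde
Product: 20 2,4-bis(tert-butyldimethylsilyloxy)-5-methoxystyrene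
Conditions: Ph3PCH3Br (1.3 equiv), NaHMDS (1.2 equiv), THF, 0 °C; then 19, −78 → 0 °C
Reagents that add atoms: methyltriphenylphosphonium bromide, C[P+](c1ccccc1)(c1ccccc1)c1ccccc1.[Br-]
Why: Wittig methylenation with an ylide made from a non-nucleophilic amide base, run cold, converts the aldehyde to the styrene without attack on the aryl silyl ethers.

**Step 12**
Reactants: 15 6-(tert-butyldimethylsilyloxy)-2-hydroxy-3-[(R)-lavandulyl]-4-methoxybenzaldehyde; 20 2,4-bis(tert-butyldimethylsilyloxy)-5-methoxystyrene (1.3 equiv)
Product: 23 (2S,4S)-5-(tert-butyldimethylsilyloxy)-2-[2,4-bis(tert-butyldimethylsilyloxy)-5-methoxyphenyl]-4,7-dimethoxy-8-[(R)-lavandulyl]chroman (2,4-cis-4-methoxyflavan), via dimethyl acetal 21 (not isolated), via oxocarbenium ion 22 (not isolated)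
Conditions: HC(OMe)3 (2 equiv), TRIP [3,3'-bis(2,4,6-triisopropylphenyl)-1,1'-binaphthyl-2,2'-diyl hydrogen phosphate] (10 mol %, its enantiomer chosen for the (2S) adduct), 5 Å MS, toluene, −40 → −20 °C
Reagents that add atoms: trimethyl orthoformate, COC(OC)OC
Why: Proposed new method: acid-catalysed acetalisation of 15 and loss of methanol give the O-methyl oxocarbenium ion 22, the O-protonated form of a 4-methoxy o-quinone methide, held as a hydrogen-bonded ion pair with the chiral phosphate through its free hydroxyl. The terminal carbon of styrene 20 adds to the cationic carbon (C3–C4) and the phenol oxygen closes on the developing benzylic cation (O1–C2) in an asynchronous inverse-demand hetero-[4+2] cycloaddition, which closes the six-membered ring C in a single intermolecular event. The closest known reactions are the racemic Brønsted-acid three-component synthesis of cis-4-methoxyflavans from salicylaldehydes, orthoformate and styrenes, and chiral-phosphoric-acid-catalysed cycloadditions of o-quinone methides with styrenes; their combination on an O-alkyl oxocarbenium ion is the untested part. C4 and C2 are set together, cis through the endo transition state, and the (S) configuration at C2 is controlled by the phosphate counter-anion, the lavandulyl center being too remote to direct. The step needs regioselectivity (inherent in the polarisation of both partners), the right O1 (only the hydroxyl next to C8 is free), chemoselectivity for the dioxygenated styrene over the lavandulyl alkenes (a weak acid and low temperature should leave the isopropenyl group unprotonated) and configurational stability at C2 (silyl ethers on ring B and low temperature disfavour C2–O1 ionisation, while re-ionisation at C4 is harmless because C4 is oxidised later).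

**Step 13**
Reactants: 23 (2S,4S)-4-methoxyflavan tris-silyl ether
Product: 24 (2S)-5-(tert-butyldimethylsilyloxy)-2-[2,4-bis(tert-butyldimethylsilyloxy)-5-methoxyphenyl]-7-methoxy-8-[(R)-lavandulyl]chroman-4-ol (C4 epimers, used crude)
Conditions: PPTS (0.2 equiv), MeCN/H2O 4:1, 25 → 40 °C; neutral work-up
Reagents that add atoms: water, O
Why: SN1 hydrolysis of the benzylic methyl ether: the C4 cation, stabilised by O1, O5 and O7 of ring A, should form under weak aqueous acid and be captured by the large excess of water, the C4 configuration being irrelevant and C2 untouched because its ionisation would require cleavage of the aryl ether bond.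

**Step 14**
Reactants: 24 (2S)-flavan-4-ol tris-silyl ether
Product: 25 (2S)-5-(tert-butyldimethylsilyloxy)-2-[2,4-bis(tert-butyldimethylsilyloxy)-5-methoxyphenyl]-7-methoxy-8-[(R)-lavandulyl]chroman-4-one
Conditions: n-Pr4N[RuO4] (5 mol %), NMO (1.5 equiv), 4 Å MS, CH2Cl2, rt
Reagents that add atoms: none
Why: Ley–Griffith oxidation turns the secondary benzylic alcohol into the ketone under neutral conditions, so both C4 epimers converge on one flavanone while the silyl-protected ring B and the alkenes are left alone.

**Step 15**
Reactants: 25 (2S)-flavanone tris-silyl ether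
Product: 26 (2S)-5-hydroxy-2-(2,4-dihydroxy-5-methoxyphenyl)-7-methoxy-8-[(R)-lavandulyl]chroman-4-one (CNP0104733.2)
Conditions: TBAF (3.3 equiv), AcOH (3.5 equiv), THF, 0 °C
Reagents that add atoms: none
Why: Fluoride cleavage of the three aryl silyl ethers; buffering with acetic acid keeps the medium non-basic, so the flavanone should not open to the chalcone, which would racemise C2 or allow reclosure through O5.

**Compound list**
1 | 2,4,6-trihydroxybenzaldehyde | O=Cc1c(O)cc(O)cc1O | starting material
2 | 2,6-dihydroxy-4-methoxybenzaldehyde | COc1cc(O)c(C=O)c(O)c1 | intermediate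
3 | 2-(tert-butyldimethylsilyloxy)-6-hydroxy-4-methoxybenzaldehyde | COc1cc(O)c(C=O)c(O[Si](C)(C)C(C)(C)C)c1 | intermediate
4 | 6-(tert-butyldimethylsilyloxy)-2-hydroxy-3-iodo-4-methoxybenzaldehyde | COc1cc(O[Si](C)(C)C(C)(C)C)c(C=O)c(O)c1I | intermediate
5 | (S)-4-benzyl-2-oxazolidinone | O=C1N[C@@H](Cc2ccccc2)CO1 | starting material
6 | 3-methylbut-2-enoyl chloride | CC(C)=CC(=O)Cl | starting material
7 | lithium salt of (S)-4-benzyl-2-oxazolidinone | [Li+].O=C1[N-][C@@H](Cc2ccccc2)CO1 | intermediate
8 | (S)-4-benzyl-3-(3-methylbut-2-enoyl)oxazolidin-2-one | CC(C)=CC(=O)N1C(=O)OC[C@@H]1Cc1ccccc1 | intermediate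
9 | prenyl bromide (1-bromo-3-methylbut-2-ene) | CC(C)=CCBr | starting material
10 | sodium (Z)-dienolate of 8 | [Na+].C=C(C)/C=C(\[O-])N1C(=O)OC[C@@H]1Cc1ccccc1 | intermediate
11 | (S)-4-benzyl-3-[(S)-5-methyl-2-(prop-1-en-2-yl)hex-4-enoyl]oxazolidin-2-one | C=C(C)[C@H](CC=C(C)C)C(=O)N1C(=O)OC[C@@H]1Cc1ccccc1 | intermediate
12 | (S)-lavandulol | C=C(C)[C@H](CC=C(C)C)CO | intermediate
13 | (S)-lavandulyl iodide | C=C(C)[C@H](CC=C(C)C)CI | intermediate
14 | (S)-lavandulylzinc iodide | C=C(C)[C@H](CC=C(C)C)C[Zn]I | intermediate
15 | 6-(tert-butyldimethylsilyloxy)-2-hydroxy-3-[(R)-lavandulyl]-4-methoxybenzaldehyde | C=C(C)[C@H](CC=C(C)C)Cc1c(OC)cc(O[Si](C)(C)C(C)(C)C)c(C=O)c1O | intermediate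
16 | 4-methoxyresorcinol | COc1ccc(O)cc1O | starting material
17 | N-(2,4-dihydroxy-5-methoxybenzylidene)-N-methylmethanaminium chloride | C[N+](C)=Cc1cc(OC)c(O)cc1O.[Cl-] | intermediate
18 | 2,4-dihydroxy-5-methoxybenzaldehyde | COc1cc(C=O)c(O)cc1O | intermediate
19 | 2,4-bis(tert-butyldimethylsilyloxy)-5-methoxybenzaldehyde | COc1cc(C=O)c(O[Si](C)(C)C(C)(C)C)cc1O[Si](C)(C)C(C)(C)C | intermediate
20 | 2,4-bis(tert-butyldimethylsilyloxy)-5-methoxystyrene | C=Cc1cc(OC)c(O[Si](C)(C)C(C)(C)C)cc1O[Si](C)(C)C(C)(C)C | intermediate
21 | dimethyl acetal of 15 | C=C(C)[C@H](CC=C(C)C)Cc1c(OC)cc(O[Si](C)(C)C(C)(C)C)c(C(OC)OC)c1O | intermediate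
22 | O-methyl oxocarbenium ion of 15 (protonated 4-methoxy o-quinone methide, chiral phosphate ion pair; cation shown) | C=C(C)[C@H](CC=C(C)C)Cc1c(OC)cc(O[Si](C)(C)C(C)(C)C)c(C=[O+]C)c1O | intermediate
23 | (2S,4S)-cis-4-methoxyflavan tris-silyl ether with (R)-lavandulyl at C8 | C=C(C)[C@H](CC=C(C)C)Cc1c(OC)cc(O[Si](C)(C)C(C)(C)C)c2c1O[C@H](c1cc(OC)c(O[Si](C)(C)C(C)(C)C)cc1O[Si](C)(C)C(C)(C)C)C[C@@H]2OC | intermediate
24 | (2S)-flavan-4-ol tris-silyl ether (C4 epimers, C4 left undefined) | C=C(C)[C@H](CC=C(C)C)Cc1c(OC)cc(O[Si](C)(C)C(C)(C)C)c2c1O[C@H](c1cc(OC)c(O[Si](C)(C)C(C)(C)C)cc1O[Si](C)(C)C(C)(C)C)CC2O | intermediate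
25 | (2S)-flavanone tris-silyl ether | C=C(C)[C@H](CC=C(C)C)Cc1c(OC)cc(O[Si](C)(C)C(C)(C)C)c2c1O[C@H](c1cc(OC)c(O[Si](C)(C)C(C)(C)C)cc1O[Si](C)(C)C(C)(C)C)CC2=O | intermediate
26 | (2S)-5-hydroxy-2-(2,4-dihydroxy-5-methoxyphenyl)-7-methoxy-8-[(R)-lavandulyl]chroman-4-one (CNP0104733.2) | C=C(C)[C@H](CC=C(C)C)Cc1c(OC)cc(O)c2c1O[C@H](c1cc(OC)c(O)cc1O)CC2=O | target

**Step count**
Total: 15 steps. Longest linear sequence: 9 steps (steps 4–8, then 12–15).

**Steps most likely to fail**

Step 12. Facial control by the phosphate may be insufficient, so that C2 forms with poor selectivity; the acid may also oligomerise the styrene or promote addition of the free phenol to the isopropenyl group. The fallback uses known chemistry and sets out from 15 and 20. The three-component reaction is run with an achiral Brønsted acid (diphenyl phosphate, 10 mol %, HC(OMe)3, CH2Cl2, 0 °C), which should give the cis adduct as a pair of diastereomers, 23 and the (2R,4R)-cis-4-methoxyflavan F1. The mixture is carried through the hydrolysis and oxidation of steps 13 and 14, so that F1 gives the (2R)-flavan-4-ol F2 and then the (2R)-flavanone tris-silyl ether F3, next to 24 and 25. Kinetic resolution by Noyori asymmetric transfer hydrogenation (RuCl(p-cymene)[(R,R)-TsDPEN], TsDPEN being N-tosyl-1,2-diphenylethane-1,2-diamine, HCO2H/Et3N, rt) is expected to reduce the (2R)-ketone faster, to the (2R,4R)-cis-flavan-4-ol F4. The unreacted (2S)-ketone is separated by chromatography, and the route is rejoined at 25.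

Step 8. The phenol may protonate the alkylzinc reagent, oxidative addition and transmetalation at the doubly ortho-substituted iodide may be slow, and β-hydride elimination from the alkylpalladium intermediate may reduce the iodide. The fallback sets out from 13 and 4 and changes the organometallic partner. Iodine–lithium exchange of 13 (t-BuLi, 2.1 equiv, Et2O, −78 °C) gives lavandulyllithium F5, which is trapped with 9-methoxy-9-borabicyclo[3.3.1]nonane as the lithium B-methoxy-B-lavandulyl borate F6. B-alkyl Suzuki–Miyaura coupling of this ate complex with 4 (PdCl2(dppf), dppf being 1,1'-bis(diphenylphosphino)ferrocene, aqueous K3PO4, DMF/THF, rt) should give 15, where the route is rejoined. The free phenol is harmless under aqueous base and no nucleophile is lost to protonation.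

Step 13. The C4 cation may lose the C3 proton to give the flav-3-ene before water captures it, and the acid may erode the silyl ethers. The fallback sets out from 23 and returns at 25 in one operation, with no new compound. DDQ in CH2Cl2/pH 7 buffer at 0 °C should abstract the hydride at C4, the most electron-rich benzylic position, which also carries the methoxy group. Water then adds to the resulting oxocarbenium ion and methanol is lost, so the ketone forms without passing through the acid-labile alcohol.

**Further compounds**
F1 | step 12 | (2R,4R)-cis-4-methoxyflavan tris-silyl ether with (R)-lavandulyl at C8 | C=C(C)[C@H](CC=C(C)C)Cc1c(OC)cc(O[Si](C)(C)C(C)(C)C)c2c1O[C@@H](c1cc(OC)c(O[Si](C)(C)C(C)(C)C)cc1O[Si](C)(C)C(C)(C)C)C[C@H]2OC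
F2 | step 12 | (2R)-flavan-4-ol tris-silyl ether (C4 epimers, C4 left undefined) | C=C(C)[C@H](CC=C(C)C)Cc1c(OC)cc(O[Si](C)(C)C(C)(C)C)c2c1O[C@@H](c1cc(OC)c(O[Si](C)(C)C(C)(C)C)cc1O[Si](C)(C)C(C)(C)C)CC2O
F3 | step 12 | (2R)-flavanone tris-silyl ether | C=C(C)[C@H](CC=C(C)C)Cc1c(OC)cc(O[Si](C)(C)C(C)(C)C)c2c1O[C@@H](c1cc(OC)c(O[Si](C)(C)C(C)(C)C)cc1O[Si](C)(C)C(C)(C)C)CC2=O
F4 | step 12 | (2R,4R)-cis-flavan-4-ol tris-silyl ether | C=C(C)[C@H](CC=C(C)C)Cc1c(OC)cc(O[Si](C)(C)C(C)(C)C)c2c1O[C@@H](c1cc(OC)c(O[Si](C)(C)C(C)(C)C)cc1O[Si](C)(C)C(C)(C)C)C[C@H]2O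
F5 | step 8 | lavandulyllithium from 13 | C=C(C)[C@H](CC=C(C)C)C[Li]
F6 | step 8 | lithium B-methoxy-B-lavandulyl-9-borabicyclo[3.3.1]nonane borate | [Li+].C=C(C)[C@H](CC=C(C)C)C[B-]1(OC)C2CCCC1CCC2
F0 | step 13 | none | none
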